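Start from the slowness of the red flask: between 5.00 h and 12.0 h it loses 8.9 percentage points of electrophile, while target gains 4.4 points.

- red: electrophile 0.20 M; nucleophile 1 equiv; free base 2 equiv; temperature 20 °C; the very flask that is asked about, followed so far
- flask: electrophile 0.20 M; nucleophile 1.00 equiv; free base 2.00 equiv; temperature 20 °C; time 20 h

red run (percent of the electrophile charged)

| time / h | target / % | electrophile / % |
|---|---|---|
| 1.00 | 9.8 | 81.6 |
| 2.00 | 15.3 | 73.0 |
| 5.00 | 20.9 | 58.7 |
| 12.0 | 25.3 | 49.8 |

(readings scatter by 0.5 percentage points)

- additions leave the volume as it is
- reactions considered so far: electrophile + nucleophile -> acid set free + target; nucleophile + acid set free <-> protonated nucleophile; acid set free + free base <-> salt of the base; target <-> isomer of the product; electrophile + acid set free -> side product; acid set free -> by-product carried off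

- dusk: at 20 h add free base, 100 % of the amount charged, then wait 6.0 h
- autumn: change nothing and wait 6.0 h more
- spring: at 20 h add electrophile, 50.0 % of the amount charged, then wait 6.0 h
- winter: at 20 h raise the temperature by 20 K, then wait 6.0 h
- dawn: at 20 h add free base, 100 % of the amount charged, then wait 6.0 h

- target, in percent of the electrophile first charged, at 20 h
- what to do for the largest gain in target; "none" if nothing gains more than 2 percentage points (dusk / autumn / spring / winter / dawn / none)
- target present, in percent of the electrophile first charged, after autumn
- target present, in percent of the electrophile first charged, after winter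

Now set two numbers side by side. The step from electrophile and nucleophile makes one target per electrophile, yet by 12.0 h the red flask has lost 50.2 % of its electrophile and shows 25.3 % of target.

Compare rates over one stretch to clear this. Count electrophile lost as target made, and made minus net gain as used: the late stretch then gives 1.98. Call this reading the made-to-used ratio m, the rate at which target is made divided by the rate at which it is used up. The stretch up to 2.00 h reads 2.31, a gap that a scatter of 0.5 points on differences this small can cover. Read a steady m as the mark of thermodynamic control between target and isomer of the product. Each point of electrophile spent then leaves a fixed share of target, and with m held, spending the full charge tops out at 49.4 %. But m is a reading at 20 °C, and a target above that ceiling requires a larger m.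

The forecast gives 27.8 % at 20 h, 29 % after autumn and 31.5 % after winter, and chooses winter, with the remark “Isomer drain is the risk, so this is uncertain”.

The flask holds 27.6 % at 20 h, 29.2 % after autumn and 65.3 % after winter, so the choice is winter, a gain of 38 points.

    electrophile + nucleophile → acid set free + target (k = 0.0200 M⁻¹ min⁻¹, Ea = 65.0 kJ mol⁻¹)
    nucleophile + acid set free ⇌ protonated nucleophile, settled at all times (K = 47000 M⁻¹, ΔH = −48.0 kJ mol⁻¹)
    acid set free + free base ⇌ salt of the base, settled at all times (K = 4.70 M⁻¹, ΔH = −21.0 kJ mol⁻¹)
    target ⇌ isomer of the product (K = 1.00, k = 0.0350 min⁻¹, Ea = 98.0 kJ mol⁻¹, ΔH = −61.0 kJ mol⁻¹)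
    electrophile + acid set free → side product (k = 0.0240 M⁻¹ min⁻¹, Ea = 74.0 kJ mol⁻¹)
    acid set free → by-product carried off (k = 0.230 min⁻¹, Ea = 73.0 kJ mol⁻¹)
    (constants at 20 °C)

That winter figure stands higher than the ceiling of 49.4 %. Target and isomer of the product relax with a half-life of 0.165 h, shorter than 20 h. Put m to use: in the flask at 20.0 h, 44.8 % of electrophile left and the read m of 1.98 give 27.3 % of target, beside the 27.6 % it holds. The repeat at 35 °C, with 14.2 % of electrophile left and 65.8 % of target, has a larger ratio, m = 4.29.

The numbers in the tables were computed for an exercise.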